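**Elm's leftover.** Start from what elm leaves at its last reading: 15% of the substrate remains and 30% is target, so 55.0% stands in unread forms.

| setting | alder | elm | noon | winter | dusk | spring |
|---|---|---|---|---|---|---|
| substrate | 19 mM | 19 mM | 19 mM | 19 mM | 19 mM | 19 mM |
| partner | 2 equiv | 8 equiv | 4.00 equiv | 4.00 equiv | 4.00 equiv | 4.00 equiv |
| temperature | −20 °C | 15 °C | 45 °C | −15 °C | 5 °C | 25 °C |
| remark | run made earlier | run made earlier |  |  |  |  |
| time |  |  | 6.0 h | 6.0 h | 6.0 h | 6.0 h |

| run | time / h | target / % | substrate / % |
|---|---|---|---|
| alder | 15.0 | 0 | 97 |
| alder | 40.0 | 0 | 90 |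
| alder | 72.0 | 0 | 84 |
| alder | 120 | 1 | 79 |
| elm | 2.00 | 6 | 59 |
| elm | 4.00 | 18 | 38 |
| elm | 8.00 | 30 | 24 |
| elm | 20.0 | 30 | 15 |

(scatter of a reading: 1.5 percentage points)

1. the flask with the highest amount of target, in percent of the substrate charged ("all alike" if they lie within 1.5 percentage points) (noon / winter / dusk / spring / all alike)
2. final target, as a percentage of the substrate charged, in noon
3. final target, as a percentage of the substrate charged, in winter
4. final target, as a percentage of the substrate charged, in dusk
5. final target, as a percentage of the substrate charged, in spring

**The ratio.** Divide the rate of target gain by the rate of substrate loss and time drops out, which leaves S = 0.353, the target held per substrate lost, read at elm's end; earlier in elm the same ratio climbs from 0.146 to 0.395, so use S once that lag is over.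

**Turning time.** By hand, more time should give more target, but elm reads 30% at 8.00 h and 30% at 20.0 h while its substrate falls from 24% to 15%.

**Turning temperature.** Cooling should stretch the lag, and alder does hold a ratio of 0.0476 at 120 h, so keep S away from winter and dusk, both colder than elm.

**Turning partner.** With partner in excess the substrate loss starts pseudo-first-order, its rate proportional to partner, so spring has half of elm's equivalents; let its warmer bath pay that back, and take spring's loss as elm's at 8.00 h, 76.0%. My reckoning then gives spring 26.8%.

**The forecast.** It names spring, with noon 28%, winter 0.1%, dusk 3% and spring 30%, a spring value above mine, and it adds: “Spring versus noon is uncertain.”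

**The flasks.** Spring leads with 24.1%, then noon 21.1%, dusk 3.96% and winter 0.0413%.

    substrate + partner ⇌ intermediate (K = 24.0 /M, k = 4.40 /M/h, Ea = 57.0 kJ/mol, ΔH = 7.00 kJ/mol)
    intermediate ⇌ target + by-product (K = 0.00370 M, k = 0.620 /h, Ea = 88.0 kJ/mol, ΔH = −29.0 kJ/mol)
    target ⇌ isomer of the product (K = 0.240, k = 0.130 /h, Ea = 102 kJ/mol, ΔH = −61.0 kJ/mol)
    (constants at 25 °C)

**Ratio reused.** Spring lost 66.6% of its substrate, so S gives 23.5%. In spring the step from intermediate to target + by-product relaxes with a half-life of 0.300 h, shorter than the 1.41 h of the substrate + partner step and short against 6.0 h. That half-life counts both directions of the step, not its forward run, and at 1.42 h spring still makes intermediate 1.63 times faster than it uses it up. In the neighbour flask, spring at 76 mM of substrate, the loss of 88.0% makes S give 31.1%, but that flask computes to 16.4% target with 67.9% as intermediate, so S read at 19 mM does not carry there.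

The numbers in the tables are calculated with constants of no real substance; noise was put on by code.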